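**Plan**
- Retrosynthetic cuts, in order: (a) the C(=O)–CH2 bond between the ketone carbon and the allylic CH2 of the furyl side chain; (b) the lactone acyl C–O bond, back to a primary/tertiary 1,4-diol; (c) the C2–CH3 group, traced back to C2–CH2OH; (d) the oxolane O1–C2 bond together with the C–O bond on that exocyclic CH2; (e) the allylic C–C bond of an acyclic 1,5-diene.
- Forward order: the chain is joined by alkylating the dianion of 3-methylbut-3-en-1-ol with an E-allyl bromide; the oxolane closes first (step 8), the lactone second (step 12), and the furyl side chain is attached last (steps 18 and 19).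
- Enabling feature: oxolane C2 is a fully substituted ether carbon whose methyl is cis to the lactone on C5. Carried as CH2OH, that carbon is the one an osmium oxo ligand attacks while the C5 side-chain oxygen is bound to the same metal, so the cis relation is built in.
- Stereochemistry: C5 and the lactone carbon C6 come from Shi epoxidation of the E-trisubstituted alkene (reagent control) and hydrolysis with inversion at the tertiary carbon. C2 comes from the chelated osmate in step 8. The E side-chain alkene comes from a stabilised Wittig reaction, and the carbinol formed in step 18 is erased by oxidation.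

Key step: step 8

Remark: O1 and C2–C5 denote the central oxolane (C2 quaternary, C5 bearing the lactone) and C6 the lactone carbon bound to C5; the same labels are used for the acyclic precursors.

**Route**

Step 1
Reactants: 1 pent-4-yn-1-ol
Product: 2 5-(benzyloxy)pent-1-yne
Conditions: NaH, BnBr, Bu4NI (cat.), THF, 0 °C → rt
Reagents that add atoms: benzyl bromide, BrCc1ccccc1
Why: Williamson ether synthesis; the sodium alkoxide is benzylated much faster than the terminal alkyne is deprotonated under these conditions.

Step 2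
Reactants: 2 5-(benzyloxy)pent-1-yne
Product: 4 (2E)-6-(benzyloxy)-3-methylhex-2-en-1-ol, via alkenyldimethylalane 3 (not isolated)
Conditions: Me3Al, Cp2ZrCl2 (0.25 equiv), CH2Cl2, 0 °C → rt; then (CH2O)n, 0 °C → rt; aqueous work-up
Reagents that add atoms: trimethylaluminium, C[Al](C)C; formaldehyde (as paraformaldehyde), C=O
Why: Zirconium-catalysed Negishi carboalumination adds CH3 and Al syn across the terminal alkyne with Al at the terminus, and the alkenylalane is hydroxymethylated with retention, which fixes the E geometry.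

Step 3
Reactants: 4 (2E)-6-(benzyloxy)-3-methylhex-2-en-1-ol
Product: 5 ({[(4E)-6-bromo-4-methylhex-4-en-1-yl]oxy}methyl)benzene
Conditions: CBr4, PPh3, CH2Cl2, 0 °C
Reagents that add atoms: tetrabromomethane, BrC(Br)(Br)Br
Why: Appel bromination converts the primary allylic alcohol into the bromide under neutral conditions, without allylic transposition or loss of the E geometry.

Step 4
Reactants: 6 3-methylbut-3-en-1-ol; 5 ({[(4E)-6-bromo-4-methylhex-4-en-1-yl]oxy}methyl)benzene
Product: 8 (6E)-10-(benzyloxy)-7-methyl-3-methylidenedec-6-en-1-ol, via dilithio dianion 7 (not isolated)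
Conditions: 6, n-BuLi (2.1 equiv), TMEDA, Et2O, 0 °C → rt; then 5, THF, −78 °C → rt; H2O
Reagents that add atoms: none
Why: Dianion alkylation; alkoxide-directed lithiation of the allylic methyl gives a 2-substituted allyl anion with two equivalent CH2 termini, which displaces the primary allylic bromide in an SN2 sense and leaves the E alkene untouched.

Step 5
Reactants: 8 (6E)-10-(benzyloxy)-7-methyl-3-methylidenedec-6-en-1-ol
Product: 9 (4E)-1,10-bis(benzyloxy)-4-methyl-8-methylidenedec-4-ene
Conditions: NaH, BnBr, Bu4NI (cat.), THF/DMF, 0 °C → rt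
Reagents that add atoms: benzyl bromide, BrCc1ccccc1
Why: Williamson ether synthesis; two identical benzyl ethers allow both primary alcohols to be released later in one hydrogenolysis.

Step 6
Reactants: 9 (4E)-1,10-bis(benzyloxy)-4-methyl-8-methylidenedec-4-ene
Product: 10 (2R,3R)-2-[3-(benzyloxy)propyl]-3-[5-(benzyloxy)-3-methylidenepentyl]-2-methyloxirane
Conditions: D-fructose-derived Shi ketone (0.3 equiv), KHSO5 (as 2KHSO5·KHSO4·K2SO4, about 1 equiv of oxidant), K2CO3, Bu4NHSO4, MeCN/CH2(OMe)2, aq. Na2B4O7 buffer (pH 10.5), 0 °C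
Reagents that add atoms: potassium peroxymonosulfate, [K+].[O-]S(=O)(=O)OO
Why: Shi epoxidation; the electrophilic chiral dioxirane attacks the electron-richer E-trisubstituted alkene through the spiro transition state in preference to the 1,1-disubstituted one, and delivers oxygen to the face that gives the (R,R)-oxirane.

Step 7
Reactants: 10 (2R,3R)-2-[3-(benzyloxy)propyl]-3-[5-(benzyloxy)-3-methylidenepentyl]-2-methyloxirane
Product: 11 (4S,5R)-1,10-bis(benzyloxy)-4-methyl-8-methylidenedecane-4,5-diol
Conditions: HClO4 (3% aq.), THF, 0 °C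
Reagents that add atoms: water, O
Why: Acid-catalysed epoxide hydrolysis; water opens the protonated oxirane at the tertiary carbon from the back side (borderline SN2), so the secondary C–O bond keeps its configuration and the tertiary centre inverts, which turns the E-derived oxirane into the anti diol.

Step 8
Reactants: 11 (4S,5R)-1,10-bis(benzyloxy)-4-methyl-8-methylidenedecane-4,5-diol
Product: 14 (2S)-5-(benzyloxy)-2-[(2R,5R)-5-[2-(benzyloxy)ethyl]-5-(hydroxymethyl)oxolan-2-yl]pentan-2-ol, via hexavalent osmium glycolate 12 (not isolated), via tetravalent osmium chelate 13 (not isolated)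
Conditions: K2OsO2(OH)4 (5 mol %), Me3NO (4 equiv), CF3CO2H, acetone/H2O, rt
Reagents that add atoms: trimethylamine N-oxide, C[N+](C)(C)[O-] (oxygen atom, passed on through the osmium oxo ligand)
Why: Diol 11 condenses with the osmate to the hexavalent osmium glycolate 12, whose O–Os=O unit adds suprafacially in a [3+2] sense across the tethered 1,1-disubstituted alkene to give the tetravalent osmium chelate 13; hydrolysis frees 14 and Me3NO returns osmium to the hexavalent state, the acid speeding cyclisation and release. The closest known reaction type is the osmium-catalysed oxidative cyclisation of 1,2-diols onto pendant alkenes, which gives cis-2,5-disubstituted oxolanes. The one ring closes 5-exo-trig: the oxygen on C5 bonds to the internal alkene carbon, which becomes C2, and an oxo ligand bonds to the terminal CH2. The one new stereocentre, C2, is fixed by the chelate, because the glycolate oxygen on C6 and the new CH2–O are both held on osmium and so lie on the same face of the ring; CH2OH therefore ends cis to the C5 side chain, and C5 is carried through unchanged. The step needs cyclisation to outrun plain dihydroxylation of the alkene and closure through the secondary rather than the tertiary oxygen; the first should be secured by the acid and by intramolecular delivery from a pre-bound glycolate, the second by the preference for a five- over a six-membered ring.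

Step 9
Reactants: 14 (2S)-5-(benzyloxy)-2-[(2R,5R)-5-[2-(benzyloxy)ethyl]-5-(hydroxymethyl)oxolan-2-yl]pentan-2-ol
Product: 15 (2S)-5-(benzyloxy)-2-[(2R,5R)-5-[2-(benzyloxy)ethyl]-5-(iodomethyl)oxolan-2-yl]pentan-2-ol
Conditions: I2, PPh3, imidazole, toluene, 70 °C
Reagents that add atoms: iodine, II
Why: Appel iodination; only the primary hydroxyl forms the alkoxyphosphonium ion, which iodide displaces on warming although the carbon is neopentyl, while the tertiary alcohol and the benzyl ethers do not react.

Step 10
Reactants: 15 (2S)-5-(benzyloxy)-2-[(2R,5R)-5-[2-(benzyloxy)ethyl]-5-(iodomethyl)oxolan-2-yl]pentan-2-ol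
Product: 16 (2S)-5-(benzyloxy)-2-[(2R,5R)-5-[2-(benzyloxy)ethyl]-5-methyloxolan-2-yl]pentan-2-ol
Conditions: Bu3SnH, AIBN (cat.), toluene, 80 °C
Reagents that add atoms: none
Why: Radical dehalogenation; the stannyl radical abstracts iodine and the primary alkyl radical takes hydrogen from Bu3SnH faster than it can fragment, so the sacrificial oxygen is deleted and C2 now carries the methyl cis to the C5 side chain.

Step 11
Reactants: 16 (2S)-5-(benzyloxy)-2-[(2R,5R)-5-[2-(benzyloxy)ethyl]-5-methyloxolan-2-yl]pentan-2-ol
Product: 17 (4S)-4-[(2R,5R)-5-(2-hydroxyethyl)-5-methyloxolan-2-yl]pentane-1,4-diol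
Conditions: H2 (1 atm), Pd/C (10 wt% Pd), EtOH, rt
Reagents that add atoms: none
Why: Catalytic hydrogenolysis cleaves both benzylic C–O bonds; no alkene remains at this stage and the oxolane and tertiary alcohol are inert.

Step 12
Reactants: 17 (4S)-4-[(2R,5R)-5-(2-hydroxyethyl)-5-methyloxolan-2-yl]pentane-1,4-diol
Product: 19 2-[(2R,5R)-2-methyl-5-[(2S)-2-methyl-5-oxooxolan-2-yl]oxolan-2-yl]acetaldehyde, via lactol aldehyde 18 (not isolated)
Conditions: TEMPO (0.2 equiv), PhI(OAc)2 (3.5 equiv), dry CH2Cl2, rt
Reagents that add atoms: none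
Why: Oxoammonium oxidation (oxidative lactonisation); both primary alcohols go to aldehydes, the one 1,4 to the tertiary hydroxyl closes to the lactol and is oxidised on to the γ-lactone, and the other stops at the aldehyde because it has no hydroxyl within reach and no water is present.

Step 13
Reactants: 20 furan-3-carbaldehyde
Product: 21 (2E)-3-(furan-3-yl)prop-2-enal
Conditions: Ph3P=CHCHO, toluene, 80 °C
Reagents that add atoms: (triphenyl-λ5-phosphanylidene)acetaldehyde, O=CC=P(c1ccccc1)(c1ccccc1)c1ccccc1
Why: Wittig olefination with a formyl-stabilised ylide, which should give the E enal and reacts with the aromatic aldehyde faster than with the less electrophilic product.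

Step 14
Reactants: 21 (2E)-3-(furan-3-yl)prop-2-enal
Product: 22 3-(furan-3-yl)propanal
Conditions: diethyl 2,6-dimethyl-1,4-dihydropyridine-3,5-dicarboxylate (1.1 equiv), dibenzylammonium trifluoroacetate (5 mol %), THF, rt
Reagents that add atoms: none
Why: Organocatalytic transfer hydrogenation; iminium activation of the enal lets the dihydropyridine deliver hydride to the β-carbon only, so neither the saturated aldehyde nor the furan is reduced.

Step 15
Reactants: 22 3-(furan-3-yl)propanal
Product: 23 ethyl (2E)-5-(furan-3-yl)-2-methylpent-2-enoate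
Conditions: Ph3P=C(CH3)CO2Et, CH2Cl2, rt
Reagents that add atoms: ethyl 2-(triphenyl-λ5-phosphanylidene)propanoate, CCOC(=O)C(C)=P(c1ccccc1)(c1ccccc1)c1ccccc1
Why: Wittig olefination with an α-branched stabilised ylide, which is expected to give the E trisubstituted enoate and thereby sets the side-chain alkene geometry of the target.

Step 16
Reactants: 23 ethyl (2E)-5-(furan-3-yl)-2-methylpent-2-enoate
Product: 24 (2E)-5-(furan-3-yl)-2-methylpent-2-en-1-ol
Conditions: i-Bu2AlH (2.2 equiv), CH2Cl2, −78 °C
Reagents that add atoms: none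
Why: 1,2-Reduction of the enoate by the aluminium hydride gives the allylic alcohol without conjugate reduction or change of alkene geometry.

Step 17
Reactants: 24 (2E)-5-(furan-3-yl)-2-methylpent-2-en-1-ol
Product: 25 3-[(3E)-5-chloro-4-methylpent-3-en-1-yl]furan
Conditions: PPh3, (Cl3C)2CO, CH2Cl2, 0 °C
Reagents that add atoms: hexachloroacetone, ClC(Cl)(Cl)C(=O)C(Cl)(Cl)Cl
Why: Appel-type chlorination; the alkoxyphosphonium ion is displaced by chloride at the primary carbon under neutral conditions, so neither allylic transposition, E/Z scrambling nor damage to the furan is expected.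

Step 18
Reactants: 25 3-[(3E)-5-chloro-4-methylpent-3-en-1-yl]furan; 19 2-[(2R,5R)-2-methyl-5-[(2S)-2-methyl-5-oxooxolan-2-yl]oxolan-2-yl]acetaldehyde
Product: 27 (5S)-5-[(2R,5R)-5-[(4E)-7-(furan-3-yl)-2-hydroxy-4-methylhept-4-en-1-yl]-5-methyloxolan-2-yl]-5-methyloxolan-2-one (both carbinol epimers), via allylbarium chloride 26 (not isolated)
Conditions: activated Ba (from BaI2 and lithium biphenylide, THF, rt); 25, −78 °C; then 19, −78 °C; aq. NH4Cl
Reagents that add atoms: none
Why: Allylbarium addition; insertion of activated barium into the allylic chloride at −78 °C gives an allylmetal that keeps the E geometry and bonds to the aldehyde through its α-carbon (the CH2) rather than the γ-carbon, faster than it attacks the lactone, and the uncontrolled carbinol centre is removed in the next step.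

Step 19
Reactants: 27 (5S)-5-[(2R,5R)-5-[(4E)-7-(furan-3-yl)-2-hydroxy-4-methylhept-4-en-1-yl]-5-methyloxolan-2-yl]-5-methyloxolan-2-one
Product: 28 (5S)-5-[(2R,5R)-5-[(4E)-7-(furan-3-yl)-4-methyl-2-oxohept-4-en-1-yl]-5-methyloxolan-2-yl]-5-methyloxolan-2-one (CNP0156092.1)
Conditions: Dess–Martin periodinane, NaHCO3, CH2Cl2, 0 °C → rt
Reagents that add atoms: none
Why: Dess–Martin oxidation under bicarbonate buffering takes the secondary alcohol to the ketone without moving the β,γ-alkene into conjugation or opening the β-alkoxy ketone, and no stereocentre of the target is touched.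

**Compound list**

1 | pent-4-yn-1-ol | C#CCCCO | starting material
2 | 5-(benzyloxy)pent-1-yne | C#CCCCOCc1ccccc1 | intermediate
3 | [(1E)-5-(benzyloxy)-2-methylpent-1-en-1-yl]dimethylalane | C[Al](C)/C=C(\C)CCCOCc1ccccc1 | intermediate
4 | (2E)-6-(benzyloxy)-3-methylhex-2-en-1-ol | OC/C=C(\C)CCCOCc1ccccc1 | intermediate
5 | ({[(4E)-6-bromo-4-methylhex-4-en-1-yl]oxy}methyl)benzene | BrC/C=C(\C)CCCOCc1ccccc1 | intermediate
6 | 3-methylbut-3-en-1-ol | C=C(C)CCO | starting material
7 | dilithio C,O-dianion of 3-methylbut-3-en-1-ol | [Li]CC(=C)CCO[Li] | intermediate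
8 | (6E)-10-(benzyloxy)-7-methyl-3-methylidenedec-6-en-1-ol | C=C(CCO)CC/C=C(\C)CCCOCc1ccccc1 | intermediate
9 | (4E)-1,10-bis(benzyloxy)-4-methyl-8-methylidenedec-4-ene | C=C(CCOCc1ccccc1)CC/C=C(\C)CCCOCc1ccccc1 | intermediate
10 | (2R,3R)-2-[3-(benzyloxy)propyl]-3-[5-(benzyloxy)-3-methylidenepentyl]-2-methyloxirane | C=C(CCOCc1ccccc1)CC[C@H]2O[C@]2(C)CCCOCc1ccccc1 | intermediate
11 | (4S,5R)-1,10-bis(benzyloxy)-4-methyl-8-methylidenedecane-4,5-diol | C=C(CCOCc1ccccc1)CC[C@@H](O)[C@@](C)(O)CCCOCc1ccccc1 | intermediate
12 | hexavalent osmium glycolate (dioxoosmium 4,5-diolate of 11) | O=[Os]1(=O)O[C@H](CCC(=C)CCOCc2ccccc2)[C@](C)(CCCOCc2ccccc2)O1 | intermediate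
13 | tetravalent osmium chelate of 14 (oxoosmium bound to the CH2–O and C6–O oxygens) | O=[Os]1OC[C@]2(CCOCc3ccccc3)CC[C@@H](O2)[C@](C)(CCCOCc3ccccc3)O1 | intermediate
14 | (2S)-5-(benzyloxy)-2-[(2R,5R)-5-[2-(benzyloxy)ethyl]-5-(hydroxymethyl)oxolan-2-yl]pentan-2-ol | c1ccccc1COCC[C@@]1(CO)CC[C@H]([C@@](C)(O)CCCOCc2ccccc2)O1 | intermediate
15 | (2S)-5-(benzyloxy)-2-[(2R,5R)-5-[2-(benzyloxy)ethyl]-5-(iodomethyl)oxolan-2-yl]pentan-2-ol | c1ccccc1COCC[C@@]1(CI)CC[C@H]([C@@](C)(O)CCCOCc2ccccc2)O1 | intermediate
16 | (2S)-5-(benzyloxy)-2-[(2R,5R)-5-[2-(benzyloxy)ethyl]-5-methyloxolan-2-yl]pentan-2-ol | c1ccccc1COCC[C@@]1(C)CC[C@H]([C@@](C)(O)CCCOCc2ccccc2)O1 | intermediate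
17 | (4S)-4-[(2R,5R)-5-(2-hydroxyethyl)-5-methyloxolan-2-yl]pentane-1,4-diol | OCC[C@@]1(C)CC[C@H]([C@@](C)(O)CCCO)O1 | intermediate
18 | 2-[(2R,5R)-5-[(2S)-5-hydroxy-2-methyloxolan-2-yl]-2-methyloxolan-2-yl]acetaldehyde (lactol aldehyde) | O=CC[C@@]1(C)CC[C@H]([C@]2(C)CCC(O)O2)O1 | intermediate
19 | 2-[(2R,5R)-2-methyl-5-[(2S)-2-methyl-5-oxooxolan-2-yl]oxolan-2-yl]acetaldehyde | O=CC[C@@]1(C)CC[C@H]([C@]2(C)CCC(=O)O2)O1 | intermediate
20 | furan-3-carbaldehyde | O=Cc1ccoc1 | starting material
21 | (2E)-3-(furan-3-yl)prop-2-enal | O=C/C=C/c1ccoc1 | intermediate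
22 | 3-(furan-3-yl)propanal | O=CCCc1ccoc1 | intermediate
23 | ethyl (2E)-5-(furan-3-yl)-2-methylpent-2-enoate | CCOC(=O)/C(C)=C/CCc1ccoc1 | intermediate
24 | (2E)-5-(furan-3-yl)-2-methylpent-2-en-1-ol | OC/C(C)=C/CCc1ccoc1 | intermediate
25 | 3-[(3E)-5-chloro-4-methylpent-3-en-1-yl]furan | ClC/C(C)=C/CCc1ccoc1 | intermediate
26 | [(2E)-5-(furan-3-yl)-2-methylpent-2-en-1-yl]barium chloride | Cl[Ba]C/C(C)=C/CCc1ccoc1 | intermediate
27 | (5S)-5-[(2R,5R)-5-[(4E)-7-(furan-3-yl)-2-hydroxy-4-methylhept-4-en-1-yl]-5-methyloxolan-2-yl]-5-methyloxolan-2-one | C/C(=C\CCc1ccoc1)CC(O)C[C@@]1(C)CC[C@H]([C@]2(C)CCC(=O)O2)O1 | intermediate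
28 | (5S)-5-[(2R,5R)-5-[(4E)-7-(furan-3-yl)-4-methyl-2-oxohept-4-en-1-yl]-5-methyloxolan-2-yl]-5-methyloxolan-2-one | C/C(=C\CCc1ccoc1)CC(=O)C[C@@]1(C)CC[C@H]([C@]2(C)CCC(=O)O2)O1 | target

**Step count**

Total: 19 steps. Longest linear sequence: 14 steps (steps 1–12, then 18 and 19, from pent-4-yn-1-ol). The furan side chain takes 5 steps (13–17) before the coupling.

**Steps most likely to fail, with fallbacks**

Step 7. The protonated oxirane may ionise partly to a tertiary cation, which would erode the inversion at C6, or it may be captured by the pendant 1,1-disubstituted alkene or by a benzyl ether oxygen instead of water. The fallback sets out from diene 9 and comes back at diol 11. Diene 9 would be epoxidised with the enantiomeric (L-fructose-derived) ketone under the conditions of step 6 to give the (2S,3S)-oxirane F1. This oxirane would then be opened with KOH in DMSO/H2O at about 100 °C. Hydroxide attacks the less substituted, secondary carbon in an SN2 sense, so C5 inverts and the tertiary C–O bond stays intact, which leads to the same (4S,5R)-diol 11 without any cationic intermediate.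

Step 18. The allylmetal may bond through its γ-carbon and give the branched alcohol, the allyl chloride may undergo Wurtz-type coupling, or the basic reagent may trigger β-elimination of the ring oxygen from the β-alkoxy aldehyde. The fallback sets out from chloride 25 and aldehyde 19 and comes back at the target 28. Chloride 25 would be treated with PhSO2Na in DMF to give the allyl sulfone F2. Deprotonation with n-BuLi in THF at −78 °C and addition of 19 would form the C–C bond at the sulfonyl-bearing carbon and give the β-hydroxy sulfone F3. Dess–Martin oxidation would give the β-keto sulfone F4. Reductive C–S cleavage with SmI2 in THF/MeOH at −78 °C, with kinetic α-protonation of the resulting dienolate, should then give 28 with the alkene still in the β,γ position.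

Step 8. Octavalent osmium formed on reoxidation may simply dihydroxylate the 1,1-disubstituted alkene before the glycolate cyclises, or the product, itself a chelating diol, may hold the metal and stop turnover. The fallback sets out from diol 11 and comes back at iodide 15, replacing steps 8 and 9. Iodoetherification (I2, NaHCO3, MeCN, 0 °C) would form the O1–C2 bond by 5-exo attack of the secondary hydroxyl on the iodonium ion and would install the CH2I group directly. C2 would then be set by substrate control only, so the C2-epimeric iodide F5 would have to be removed by chromatography before step 10.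

**Further compounds**

F1 | step 7 | (2S,3S)-2-[3-(benzyloxy)propyl]-3-[5-(benzyloxy)-3-methylidenepentyl]-2-methyloxirane | C=C(CCOCc1ccccc1)CC[C@@H]2O[C@@]2(C)CCCOCc1ccccc1
F2 | step 18 | 3-[(3E)-5-(benzenesulfonyl)-4-methylpent-3-en-1-yl]furan | O=S(=O)(C/C(C)=C/CCc1ccoc1)c1ccccc1
F3 | step 18 | (5S)-5-[(2R,5R)-5-[(4E)-3-(benzenesulfonyl)-7-(furan-3-yl)-2-hydroxy-4-methylhept-4-en-1-yl]-5-methyloxolan-2-yl]-5-methyloxolan-2-one | C/C(=C\CCc1ccoc1)C(S(=O)(=O)c1ccccc1)C(O)C[C@@]1(C)CC[C@H]([C@]2(C)CCC(=O)O2)O1
F4 | step 18 | (5S)-5-[(2R,5R)-5-[(4E)-3-(benzenesulfonyl)-7-(furan-3-yl)-4-methyl-2-oxohept-4-en-1-yl]-5-methyloxolan-2-yl]-5-methyloxolan-2-one | C/C(=C\CCc1ccoc1)C(S(=O)(=O)c1ccccc1)C(=O)C[C@@]1(C)CC[C@H]([C@]2(C)CCC(=O)O2)O1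
F5 | step 8 | (2S)-5-(benzyloxy)-2-[(2R,5S)-5-[2-(benzyloxy)ethyl]-5-(iodomethyl)oxolan-2-yl]pentan-2-ol | c1ccccc1COCC[C@]1(CI)CC[C@H]([C@@](C)(O)CCCOCc2ccccc2)O1
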